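**Retrosynthetic overview**
1. The target is an ent-matairesinol lactone (3S,4S) carrying two β-5-linked guaiacylpropane units: one closed (trans-dihydrobenzofuran), one open (erythro diol). Both share the same (S) benzylic CH(CH2OH) centre, so one auxiliary-controlled anti-aldol serves both.
2. The 8–8′ bond of the lactone is not made by the usual lactone α-benzylation. It is made by oxidative heterocoupling of an Evans imide enolate (ring B arm) with an ester enolate (ring C arm); the auxiliary fixes C-4 and C-3 is equilibrated to trans.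
3. The β-5 units are added late on the dihalide core: Pd/zinc-enolate arylation puts an arylacetyl imide on the aryl iodide first and on the aryl bromide second, and each is followed by a Mg-catalysed anti-aldol with O-benzylvanillin.
4. Ring order: butyrolactone first (reduction/lactonisation), then the dihydrobenzofuran (acid-mediated SN1 closure, trans). The second β-5 unit is kept open, and hydrogenolysis finishes the synthesis.

Assumption: in the MgCl2/Et3N/TMSCl anti-aldol the chelated (Z)-enolate of the N-acyl oxazolidinone is attacked on the face opposite the 4-benzyl group (the same face as in an Evans alkylation); if the sense were reversed, the enantiomer of 15 would be used.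

**Step 1**
Reactants: 1 3-(4-hydroxy-3-methoxyphenyl)propanoic acid (dihydroferulic acid)
Product: 2 3-(3-bromo-4-hydroxy-5-methoxyphenyl)propanoic acid
Conditions: Br2 (1.05 equiv), AcOH, rt
Reagents that add atoms: bromine BrBr
Why: Electrophilic aromatic bromination; the free phenol (para position blocked) directs bromine to its only open ortho position, as in the bromination of vanillin or eugenol.

**Step 2**
Reactants: 2 3-(3-bromo-4-hydroxy-5-methoxyphenyl)propanoic acid
Product: 3 3-[4-(benzyloxy)-3-bromo-5-methoxyphenyl]propanoic acid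
Conditions: BnBr (1.1 equiv), NaOH (2.2 equiv), EtOH/H2O, reflux; then aq. HCl
Reagents that add atoms: benzyl bromide BrCc1ccccc1
Why: Williamson ether synthesis on the dianion, in which the phenoxide is far more nucleophilic than the carboxylate; benzyl survives every later step and is removed last.

**Step 3**
Reactants: 3 3-[4-(benzyloxy)-3-bromo-5-methoxyphenyl]propanoic acid; 4 (R)-4-benzyloxazolidin-2-one
Product: 6 (R)-4-benzyl-3-{3-[4-(benzyloxy)-3-bromo-5-methoxyphenyl]propanoyl}oxazolidin-2-one, via mixed pivalic anhydride 5 (not isolated)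
Conditions: PivCl, Et3N, THF, −20 °C; then 4, LiCl, rt
Reagents that add atoms: pivaloyl chloride CC(C)(C)C(Cl)=O (its atoms appear in intermediate 5 only)
Why: N-acylation of the Evans auxiliary through a mixed anhydride (LiCl/Et3N activation); no stereocentre is formed, and the (R)-auxiliary is installed to control C-4 of the lactone in step 6.

**Step 4**
Reactants: 7 methyl 3-(4-hydroxy-3-methoxyphenyl)propanoate (methyl dihydroferulate)
Product: 8 methyl 3-(4-hydroxy-3-iodo-5-methoxyphenyl)propanoate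
Conditions: NIS, TsOH·H2O (10 mol%), MeCN, rt
Reagents that add atoms: N-iodosuccinimide O=C1CCC(=O)N1I
Why: Electrophilic aromatic iodination ortho to the free phenol (para blocked); this gives the aryl iodide that will later be coupled before the aryl bromide of the other ring.

**Step 5**
Reactants: 8 methyl 3-(4-hydroxy-3-iodo-5-methoxyphenyl)propanoate
Product: 9 methyl 3-[3-iodo-5-methoxy-4-(methoxymethoxy)phenyl]propanoate
Conditions: MOMCl, iPr2NEt, CH2Cl2, 0 °C → rt
Reagents that add atoms: chloromethyl methyl ether COCCl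
Why: Acetal (MOM ether) formation on the phenol; MOM tolerates LDA, Cu(II), hydride and Pd/Zn chemistry and is later removed by the same acid that closes the dihydrobenzofuran.

**Step 6**
Reactants: 6 (R)-4-benzyl-3-{3-[4-(benzyloxy)-3-bromo-5-methoxyphenyl]propanoyl}oxazolidin-2-one; 9 methyl 3-[3-iodo-5-methoxy-4-(methoxymethoxy)phenyl]propanoate
Product: 12 methyl (2S,3S)-3-{[4-(benzyloxy)-3-bromo-5-methoxyphenyl]methyl}-4-[(R)-4-benzyl-2-oxooxazolidin-3-yl]-2-{[3-iodo-5-methoxy-4-(methoxymethoxy)phenyl]methyl}-4-oxobutanoate, via lithium Z-enolate of the imide 10 (not isolated), via lithium enolate of the ester 11 (not isolated)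
Conditions: 6 (1 equiv), 9 (1.5 equiv), LDA (2.6 equiv), THF, −78 °C; then Cu(II) 2-ethylhexanoate (2.6 equiv), −78 °C → rt
Reagents that add atoms: lithium diisopropylamide CC(C)N([Li])C(C)C (lithium appears in 10 and 11 only)
Why: Intermolecular oxidative enolate heterocoupling (Cu(II) single-electron oxidation of the mixed imide/ester enolate aggregate) forges the 8–8′ bond; the chelated (Z)-imide enolate reacts on the face opposite the auxiliary benzyl group, which fixes the imide-bearing centre as S (the future lactone C-4), while the ester-bearing centre forms mainly syn and its epimer is corrected in step 7.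

**Step 7**
Reactants: 12 methyl (2S,3S)-3-{[4-(benzyloxy)-3-bromo-5-methoxyphenyl]methyl}-4-[(R)-4-benzyl-2-oxooxazolidin-3-yl]-2-{[3-iodo-5-methoxy-4-(methoxymethoxy)phenyl]methyl}-4-oxobutanoate
Product: 14 (3S,4S)-4-{[4-(benzyloxy)-3-bromo-5-methoxyphenyl]methyl}-3-{[3-iodo-5-methoxy-4-(methoxymethoxy)phenyl]methyl}oxolan-2-one, via hydroxy ester 13 (not isolated)
Conditions: LiBH4, MeOH (1 equiv), THF, 0 °C; then DBU (0.3 equiv), CH2Cl2, rt
Reagents that add atoms: none
Why: Chemoselective hydride reduction of the N-acyl oxazolidinone (faster than the methyl ester) releases the auxiliary and the new alcohol lactonises onto the neighbouring ester; DBU then equilibrates the α-centre to the thermodynamically favoured trans-2,3-dibenzylbutyrolactone, so C-3 (S) follows from C-4 (S).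

**Step 8**
Reactants: 14 (3S,4S)-4-{[4-(benzyloxy)-3-bromo-5-methoxyphenyl]methyl}-3-{[3-iodo-5-methoxy-4-(methoxymethoxy)phenyl]methyl}oxolan-2-one; 15 (S)-3-acetyl-4-benzyloxazolidin-2-one
Product: 17 (S)-4-benzyl-3-[2-(aryl)acetyl]oxazolidin-2-one in which aryl = 5-{[(3S,4S)-4-{[4-(benzyloxy)-3-bromo-5-methoxyphenyl]methyl}-2-oxooxolan-3-yl]methyl}-3-methoxy-2-(methoxymethoxy)phenyl (14 with I replaced by the CH2C(=O)-auxiliary group), via chlorozinc enolate 16 (not isolated)
Conditions: 15 (1.3 equiv), LiHMDS, THF, −78 °C; ZnCl2; then 14, Pd(dba)2 (5 mol%), Q-Phos (5 mol%), THF, rt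
Reagents that add atoms: zinc chloride Cl[Zn]Cl (zinc and chlorine appear in 16 only)
Why: Palladium-catalysed α-arylation of a zinc imide enolate (Negishi/Reformatsky-type); with only a slight excess of enolate at room temperature oxidative addition occurs at C–I only, so the aryl bromide is kept for step 11, and the weakly basic zinc enolate leaves the lactone untouched.

**Step 9**
Reactants: 17 (S)-4-benzyl-3-[2-(aryl)acetyl]oxazolidin-2-one (aryl as defined in step 8); 18 4-(benzyloxy)-3-methoxybenzaldehyde (O-benzylvanillin)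
Product: 19 (S)-4-benzyl-3-[(2R,3S)-2-(aryl)-3-[4-(benzyloxy)-3-methoxyphenyl]-3-(trimethylsilyloxy)propanoyl]oxazolidin-2-one (aryl as in 17)
Conditions: 18 (1.5 equiv), MgCl2 (20 mol%), Et3N, TMSCl, EtOAc, rt
Reagents that add atoms: chlorotrimethylsilane C[Si](C)(C)Cl
Why: Evans magnesium-halide-catalysed direct anti-aldol (soft enolisation, silyl trapping of the aldolate); the chelated (Z)-enolate is attacked anti to the auxiliary benzyl group through a boat transition state, giving the (2R,3S) anti adduct whose α-centre becomes C-3 (S) of the dihydrobenzofuran.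

**Step 10**
Reactants: 19 (S)-4-benzyl-3-[(2R,3S)-2-(aryl)-3-[4-(benzyloxy)-3-methoxyphenyl]-3-(trimethylsilyloxy)propanoyl]oxazolidin-2-one
Product: 22 (3S,4S)-4-{[4-(benzyloxy)-3-bromo-5-methoxyphenyl]methyl}-3-({(2R,3S)-2-[4-(benzyloxy)-3-methoxyphenyl]-3-(hydroxymethyl)-7-methoxy-2,3-dihydro-1-benzofuran-5-yl}methyl)oxolan-2-one, via silylated diol 20 (not isolated), via phenolic triol 21 (not isolated)
Conditions: LiBH4, MeOH (1 equiv), THF, 0 °C; then HCl (1.25 M in MeOH), 40 °C
Reagents that add atoms: none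
Why: Reductive removal of the auxiliary (imide to CH2OH) is followed by acid-mediated intramolecular SN1 etherification: HCl/MeOH cleaves the TMS and MOM ethers and ionises the p-benzyloxybenzylic alcohol, and the freed phenol traps the cation (5-exo) under thermodynamic control, so the untouched C-3 (S) dictates the 2,3-trans ring with C-2 (R).

**Step 11**
Reactants: 22 (3S,4S)-4-{[4-(benzyloxy)-3-bromo-5-methoxyphenyl]methyl}-3-({(2R,3S)-2-[4-(benzyloxy)-3-methoxyphenyl]-3-(hydroxymethyl)-7-methoxy-2,3-dihydro-1-benzofuran-5-yl}methyl)oxolan-2-one; 15 (S)-3-acetyl-4-benzyloxazolidin-2-one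
Product: 24 (S)-4-benzyl-3-[2-(aryl)acetyl]oxazolidin-2-one in which aryl is the ring of 22 that carried Br (22 with Br replaced by the CH2C(=O)-auxiliary group), via bromozinc enolate 23 (not isolated)
Conditions: 15 (3 equiv), LiHMDS (2.9 equiv), THF, −78 °C; ZnBr2 (3 equiv); then 22, Pd(dba)2 (5 mol%), Q-Phos (5 mol%), THF, 50 °C
Reagents that add atoms: zinc bromide Br[Zn]Br (zinc and bromine appear in 23 only)
Why: Second palladium-catalysed zinc-enolate α-arylation (Negishi/Reformatsky-type), now at the remaining aryl bromide at 50 °C; transmetalation with ZnBr2 gives the bromozinc enolate, so bromide is the only halide at zinc and palladium, and this coupling type tolerates the free primary hydroxyl, which only consumes extra zinc enolate.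

**Step 12**
Reactants: 24 (S)-4-benzyl-3-[2-(aryl)acetyl]oxazolidin-2-one (aryl as defined in step 11); 18 4-(benzyloxy)-3-methoxybenzaldehyde
Product: 25 (S)-4-benzyl-3-[(2R,3S)-2-(aryl)-3-[4-(benzyloxy)-3-methoxyphenyl]-3-(trimethylsilyloxy)propanoyl]oxazolidin-2-one in which aryl is that of 24 with its CH2OH converted to CH2OSiMe3
Conditions: 18 (1.5 equiv), MgCl2 (20 mol%), Et3N, TMSCl (3 equiv), EtOAc, rt; pH 7 work-up
Reagents that add atoms: chlorotrimethylsilane C[Si](C)(C)Cl
Why: Second Evans Mg-catalysed anti-aldol under the same auxiliary control gives the (2R,3S) anti adduct, which is the erythro (7S,8S) arrangement of the open β-5 unit; the primary alcohol is silylated in passing and no acid is used, so the benzylic centre cannot ionise.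

**Step 13**
Reactants: 25 bis-silylated anti-aldol imide
Product: 27 (3S,4S)-3-({(2R,3S)-2-[4-(benzyloxy)-3-methoxyphenyl]-3-(hydroxymethyl)-7-methoxy-2,3-dihydro-1-benzofuran-5-yl}methyl)-4-({4-(benzyloxy)-3-[(1S,2S)-1-[4-(benzyloxy)-3-methoxyphenyl]-1,3-dihydroxypropan-2-yl]-5-methoxyphenyl}methyl)oxolan-2-one, via bis-silylated alcohol 26 (not isolated)
Conditions: LiBH4, MeOH (1 equiv), THF, 0 °C; then K2CO3 (cat.), MeOH, 0 °C
Reagents that add atoms: none
Why: Hydride reduction of the acyl oxazolidinone to the primary alcohol while the secondary carbinol is silyl-protected (no retro-aldol), then base-catalysed methanolysis of both TMS ethers, conditions that cannot ionise the C-7–O bond.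

**Step 14**
Reactants: 27 tri-O-benzyl ether of the target
Product: 28 (3S,4S)-3-{[(2R,3S)-2-(4-hydroxy-3-methoxyphenyl)-3-(hydroxymethyl)-7-methoxy-2,3-dihydro-1-benzofuran-5-yl]methyl}-4-({3-[(1S,2S)-1,3-dihydroxy-1-(4-hydroxy-3-methoxyphenyl)propan-2-yl]-4-hydroxy-5-methoxyphenyl}methyl)oxolan-2-one (CNP0199264.1)
Conditions: H2 (1 atm), 10% Pd/C, EtOAc/EtOH, rt
Reagents that add atoms: none
Why: Catalytic hydrogenolysis of the three aryl benzyl ethers under neutral conditions at 1 atm, where O-benzyl cleavage is much faster than hydrogenolysis of the benzylic C–O bonds of the dihydrobenzofuran and of the free benzylic alcohol; no stereocentre is touched.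

**Compound list**
1 | 3-(4-hydroxy-3-methoxyphenyl)propanoic acid | COc1cc(CCC(=O)O)ccc1O | starting material
2 | 3-(3-bromo-4-hydroxy-5-methoxyphenyl)propanoic acid | COc1cc(CCC(=O)O)cc(Br)c1O | intermediate
3 | 3-[4-(benzyloxy)-3-bromo-5-methoxyphenyl]propanoic acid | COc1cc(CCC(=O)O)cc(Br)c1OCc1ccccc1 | intermediate
4 | (R)-4-benzyloxazolidin-2-one | O=C1N[C@H](Cc2ccccc2)CO1 | starting material
5 | mixed anhydride of 3 with pivalic acid | COc1cc(CCC(=O)OC(=O)C(C)(C)C)cc(Br)c1OCc1ccccc1 | intermediate (not isolated)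
6 | (R)-4-benzyl-3-{3-[4-(benzyloxy)-3-bromo-5-methoxyphenyl]propanoyl}oxazolidin-2-one | COc1cc(CCC(=O)N2C(=O)OC[C@H]2Cc2ccccc2)cc(Br)c1OCc1ccccc1 | intermediate
7 | methyl 3-(4-hydroxy-3-methoxyphenyl)propanoate | COC(=O)CCc1ccc(O)c(OC)c1 | starting material
8 | methyl 3-(4-hydroxy-3-iodo-5-methoxyphenyl)propanoate | COC(=O)CCc1cc(I)c(O)c(OC)c1 | intermediate
9 | methyl 3-[3-iodo-5-methoxy-4-(methoxymethoxy)phenyl]propanoate | COC(=O)CCc1cc(I)c(OCOC)c(OC)c1 | intermediate
10 | lithium (Z)-enolate of imide 6 | COc1cc(C/C=C(\O[Li])N2C(=O)OC[C@H]2Cc2ccccc2)cc(Br)c1OCc1ccccc1 | intermediate (not isolated)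
11 | lithium enolate of ester 9 | COC(O[Li])=CCc1cc(I)c(OCOC)c(OC)c1 | intermediate (not isolated)
12 | methyl (2S,3S)-3-{[4-(benzyloxy)-3-bromo-5-methoxyphenyl]methyl}-4-[(R)-4-benzyl-2-oxooxazolidin-3-yl]-2-{[3-iodo-5-methoxy-4-(methoxymethoxy)phenyl]methyl}-4-oxobutanoate (major epimer; the C-2 epimer converges in step 7) | COc1cc(C[C@H](C(=O)N2C(=O)OC[C@H]2Cc2ccccc2)[C@@H](C(=O)OC)Cc2cc(OC)c(OCOC)c(I)c2)cc(Br)c1OCc1ccccc1 | intermediate
13 | methyl (2S,3S)-3-{[4-(benzyloxy)-3-bromo-5-methoxyphenyl]methyl}-4-hydroxy-2-{[3-iodo-5-methoxy-4-(methoxymethoxy)phenyl]methyl}butanoate | COc1cc(C[C@H](CO)[C@@H](C(=O)OC)Cc2cc(OC)c(OCOC)c(I)c2)cc(Br)c1OCc1ccccc1 | intermediate (not isolated)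
14 | (3S,4S)-4-{[4-(benzyloxy)-3-bromo-5-methoxyphenyl]methyl}-3-{[3-iodo-5-methoxy-4-(methoxymethoxy)phenyl]methyl}oxolan-2-one | COc1cc(C[C@@H]2COC(=O)[C@H]2Cc2cc(OC)c(OCOC)c(I)c2)cc(Br)c1OCc1ccccc1 | intermediate
15 | (S)-3-acetyl-4-benzyloxazolidin-2-one | CC(=O)N1C(=O)OC[C@@H]1Cc1ccccc1 | starting material
16 | chlorozinc enolate of 15 | C=C(O[Zn]Cl)N1C(=O)OC[C@@H]1Cc1ccccc1 | intermediate (not isolated)
17 | arylacetyl imide: 14 with I replaced by CH2C(=O)-[(S)-4-benzyl-2-oxooxazolidin-3-yl] | COc1cc(C[C@@H]2COC(=O)[C@H]2Cc2cc(OC)c(OCOC)c(CC(=O)N3C(=O)OC[C@@H]3Cc3ccccc3)c2)cc(Br)c1OCc1ccccc1 | intermediate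
18 | 4-(benzyloxy)-3-methoxybenzaldehyde | COc1cc(C=O)ccc1OCc1ccccc1 | starting material
19 | (2R,3S) anti-aldol TMS ether of 17 with 18 | COc1cc(C[C@@H]2COC(=O)[C@H]2Cc2cc(OC)c(OCOC)c([C@@H](C(=O)N3C(=O)OC[C@@H]3Cc3ccccc3)[C@H](O[Si](C)(C)C)c3ccc(OCc4ccccc4)c(OC)c3)c2)cc(Br)c1OCc1ccccc1 | intermediate
20 | (3S,4S)-4-{[4-(benzyloxy)-3-bromo-5-methoxyphenyl]methyl}-3-{[3-{(1S,2S)-1-[4-(benzyloxy)-3-methoxyphenyl]-3-hydroxy-1-(trimethylsilyloxy)propan-2-yl}-5-methoxy-4-(methoxymethoxy)phenyl]methyl}oxolan-2-one | COc1cc(C[C@@H]2COC(=O)[C@H]2Cc2cc(OC)c(OCOC)c([C@@H](CO)[C@H](O[Si](C)(C)C)c3ccc(OCc4ccccc4)c(OC)c3)c2)cc(Br)c1OCc1ccccc1 | intermediate (not isolated)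
21 | (3S,4S)-4-{[4-(benzyloxy)-3-bromo-5-methoxyphenyl]methyl}-3-{[3-{(1S,2S)-1-[4-(benzyloxy)-3-methoxyphenyl]-1,3-dihydroxypropan-2-yl}-4-hydroxy-5-methoxyphenyl]methyl}oxolan-2-one | COc1cc(C[C@@H]2COC(=O)[C@H]2Cc2cc(OC)c(O)c([C@@H](CO)[C@H](O)c3ccc(OCc4ccccc4)c(OC)c3)c2)cc(Br)c1OCc1ccccc1 | intermediate (not isolated)
22 | (3S,4S)-4-{[4-(benzyloxy)-3-bromo-5-methoxyphenyl]methyl}-3-({(2R,3S)-2-[4-(benzyloxy)-3-methoxyphenyl]-3-(hydroxymethyl)-7-methoxy-2,3-dihydro-1-benzofuran-5-yl}methyl)oxolan-2-one | COc1cc(C[C@@H]2COC(=O)[C@H]2Cc2cc(OC)c3c(c2)[C@@H](CO)[C@H](c2ccc(OCc4ccccc4)c(OC)c2)O3)cc(Br)c1OCc1ccccc1 | intermediate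
23 | bromozinc enolate of 15 | C=C(O[Zn]Br)N1C(=O)OC[C@@H]1Cc1ccccc1 | intermediate (not isolated)
24 | arylacetyl imide: 22 with Br replaced by CH2C(=O)-[(S)-4-benzyl-2-oxooxazolidin-3-yl] | COc1cc(C[C@@H]2COC(=O)[C@H]2Cc2cc(OC)c3c(c2)[C@@H](CO)[C@H](c2ccc(OCc4ccccc4)c(OC)c2)O3)cc(CC(=O)N2C(=O)OC[C@@H]2Cc2ccccc2)c1OCc1ccccc1 | intermediate
25 | (2R,3S) anti-aldol of 24 with 18, as bis-TMS ether (secondary OSiMe3 and CH2OSiMe3) | COc1cc(C[C@@H]2COC(=O)[C@H]2Cc2cc(OC)c3c(c2)[C@@H](CO[Si](C)(C)C)[C@H](c2ccc(OCc4ccccc4)c(OC)c2)O3)cc([C@@H](C(=O)N2C(=O)OC[C@@H]2Cc2ccccc2)[C@H](O[Si](C)(C)C)c2ccc(OCc3ccccc3)c(OC)c2)c1OCc1ccccc1 | intermediate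
26 | 25 with the acyl oxazolidinone reduced to CH2OH [(1S,2S) unit, both TMS ethers still in place] | COc1cc(C[C@@H]2COC(=O)[C@H]2Cc2cc(OC)c3c(c2)[C@@H](CO[Si](C)(C)C)[C@H](c2ccc(OCc4ccccc4)c(OC)c2)O3)cc([C@@H](CO)[C@H](O[Si](C)(C)C)c2ccc(OCc3ccccc3)c(OC)c2)c1OCc1ccccc1 | intermediate (not isolated)
27 | tri-O-benzyl ether of the target (full name in step 13) | COc1cc(C[C@@H]2COC(=O)[C@H]2Cc2cc(OC)c3c(c2)[C@@H](CO)[C@H](c2ccc(OCc4ccccc4)c(OC)c2)O3)cc([C@@H](CO)[C@H](O)c2ccc(OCc3ccccc3)c(OC)c2)c1OCc1ccccc1 | intermediate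
28 | CNP0199264.1 (full name in step 14) | COc1cc([C@@H](O)[C@H](CO)c2cc(C[C@@H]3COC(=O)[C@H]3Cc3cc(OC)c4c(c3)[C@@H](CO)[C@H](c3ccc(O)c(OC)c3)O4)cc(OC)c2O)ccc1O | target

**Totals**
Total step count: 14. Longest linear sequence: 12 steps (1 → 28 through steps 1–3 and 6–14).

**The three steps most likely to fail**

Step 6, oxidative heterocoupling (cross- versus homo-coupling and facial control). The fallback replaces the oxidative coupling by a polar SN2 construction of the same bond; it sets out from 9 and 6, through their enolates 11 and 10, and comes back at 12. Enolate 11 is hydroxylated with 2-(phenylsulfonyl)-3-phenyloxaziridine to give racemic methyl 2-hydroxy-3-[3-iodo-5-methoxy-4-(methoxymethoxy)phenyl]propanoate F1. Tf2O/2,6-lutidine (CH2Cl2, −78 °C) converts it into methyl 3-[3-iodo-5-methoxy-4-(methoxymethoxy)phenyl]-2-{[(trifluoromethyl)sulfonyl]oxy}propanoate F2. The lithium imide enolate 10 then displaces the triflate (THF, −78 °C, auxiliary-controlled at the imide carbon) to give 12 together with its C-2 epimer, and both converge on 14 in step 7.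

Step 8, Pd coupling of the N-acetyl imide zinc enolate (enolate stability, I versus Br selectivity). The fallback builds the arylacetyl imide by allylation, oxidative cleavage and acylation; it sets out from 14 and comes back at 17. Stille coupling with allyltributylstannane (Pd(PPh3)4, toluene, 80 °C, C–I only) gives (3S,4S)-4-{[4-(benzyloxy)-3-bromo-5-methoxyphenyl]methyl}-3-{[3-methoxy-4-(methoxymethoxy)-5-(prop-2-en-1-yl)phenyl]methyl}oxolan-2-one F3. OsO4 (cat.)/NaIO4/2,6-lutidine cleaves the alkene to the arylacetaldehyde (14 with I replaced by CH2CHO) F4, and Pinnick oxidation gives the arylacetic acid (14 with I replaced by CH2CO2H) F5. PivCl/Et3N forms the mixed pivalic anhydride of that acid F6, which acylates (S)-4-benzyloxazolidin-2-one (LiCl, THF) to give 17.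

Step 12 (and its twin, step 9), Mg-catalysed anti-aldol of an arylacetyl imide. The anti selectivity is established for simpler N-acyl groups but not for α-aryl ones; in step 9 an error at the carbinol is erased by the SN1 closure, but step 12 must deliver the erythro unit. The fallback changes from catalytic soft enolisation with a closed Mg-bound transition state to a preformed boron enolate and an externally activated aldehyde (open transition state); it sets out from 24 and comes back at 27. Bu2BOTf (2.2 equiv)/iPr2NEt (CH2Cl2, 0 °C) converts 24 into the dibutylboron (Z)-enolate whose primary hydroxyl is capped as the dibutylborinate F7. This is added at −78 °C to aldehyde 18 precomplexed with Et2AlCl; the anti-selective open transition state uses the same enolate face, and aqueous work-up gives the free (2R,3S) anti-aldol imide (25 without its two silyl groups) F8. LiBH4/MeOH (THF, 0 °C) reduces it directly to 27.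

**Further compounds**
F1 | step 6 | methyl 2-hydroxy-3-[3-iodo-5-methoxy-4-(methoxymethoxy)phenyl]propanoate (racemic) | COC(=O)C(O)Cc1cc(I)c(OCOC)c(OC)c1
F2 | step 6 | methyl 3-[3-iodo-5-methoxy-4-(methoxymethoxy)phenyl]-2-{[(trifluoromethyl)sulfonyl]oxy}propanoate (racemic) | COC(=O)C(OS(=O)(=O)C(F)(F)F)Cc1cc(I)c(OCOC)c(OC)c1
F3 | step 8 | (3S,4S)-4-{[4-(benzyloxy)-3-bromo-5-methoxyphenyl]methyl}-3-{[3-methoxy-4-(methoxymethoxy)-5-(prop-2-en-1-yl)phenyl]methyl}oxolan-2-one | COc1cc(C[C@@H]2COC(=O)[C@H]2Cc2cc(OC)c(OCOC)c(CC=C)c2)cc(Br)c1OCc1ccccc1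
F4 | step 8 | arylacetaldehyde: 14 with I replaced by CH2CHO | COc1cc(C[C@@H]2COC(=O)[C@H]2Cc2cc(OC)c(OCOC)c(CC=O)c2)cc(Br)c1OCc1ccccc1
F5 | step 8 | arylacetic acid: 14 with I replaced by CH2CO2H | COc1cc(C[C@@H]2COC(=O)[C@H]2Cc2cc(OC)c(OCOC)c(CC(=O)O)c2)cc(Br)c1OCc1ccccc1
F6 | step 8 | mixed pivalic anhydride of F5 | COc1cc(C[C@@H]2COC(=O)[C@H]2Cc2cc(OC)c(OCOC)c(CC(=O)OC(=O)C(C)(C)C)c2)cc(Br)c1OCc1ccccc1
F7 | step 12 | dibutylboron (Z)-enolate of 24 with the CH2OH capped as dibutylborinate | COc1cc(C[C@@H]2COC(=O)[C@H]2Cc2cc(OC)c3c(c2)[C@@H](COB(CCCC)CCCC)[C@H](c2ccc(OCc4ccccc4)c(OC)c2)O3)cc(/C=C(\OB(CCCC)CCCC)N2C(=O)OC[C@@H]2Cc2ccccc2)c1OCc1ccccc1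
F8 | step 12 | free (2R,3S) anti-aldol imide (25 without its two trimethylsilyl groups) | COc1cc(C[C@@H]2COC(=O)[C@H]2Cc2cc(OC)c3c(c2)[C@@H](CO)[C@H](c2ccc(OCc4ccccc4)c(OC)c2)O3)cc([C@@H](C(=O)N2C(=O)OC[C@@H]2Cc2ccccc2)[C@H](O)c2ccc(OCc3ccccc3)c(OC)c2)c1OCc1ccccc1
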